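**Retrosynthetic overview**

1. The strategy rests on the fully substituted quinone ring C1–C4 (C2 carries CH3, C3 carries chain carbon C1') fused at C4a/C8a to an unsubstituted benzo ring. C2 and C3 are the carbons of a 2-alkyne, C1 is a carbene carbon, C4 a carbonyl ligand and the benzo ring the phenyl group of the carbene, so a Dötz benzannulation closes this ring.
2. The alkyne is the C35 skipped enyne made from the C40 allylic bromide (C1') and prop-1-ynylmagnesium bromide. The chain is cut at C4'–C5', C12'–C13' and C24'–C25', each made by Li2CuCl4-catalysed coupling of an alkyl Grignard reagent with a primary allylic bromide.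
3. Building blocks: an ω-brominated prenyl ether (C1'–C4'), (S)-citronellyl bromide (C5'–C12'), an ω-brominated farnesyl ether (C13'–C24') and hydrogenated (S)-citronellyl bromide (C25'–C32'). C7' and C27' come from (S)-citronellol; C11' comes from an asymmetric hydrogenation of an (E)-2-methylalk-2-enoic acid with Ru(OAc)2[(R)-H8-BINAP].
4. Ring order: the benzo ring is bought as phenyllithium; the oxygenated ring is the only ring formed (step 23), and step 24 oxidises it to the quinone.

Key step: step 23

Remark: the chain is numbered C1' (on quinone C3) to C32'. CIP analysis of the given structure gives 7'S, 11'R, 27'S, all three with the spatial sense of C3 in (S)-citronellol. (2E,6E)-Farnesol and solutions of phenyllithium and prop-1-ynylmagnesium bromide are taken as commercial.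

**Route**

Step 1
Reactants: 1 (S)-citronellol
Product: 2 (S)-citronellyl bromide [(6S)-8-bromo-2,6-dimethyloct-2-ene]
Conditions: CBr4, PPh3, CH2Cl2, 0 °C
Reagents that add atoms: carbon tetrabromide, BrC(Br)(Br)Br
Why: Appel bromination displaces the primary alkoxyphosphonium group by SN2 and touches neither the trisubstituted alkene nor the stereocentre.

Step 2
Reactants: 2 (S)-citronellyl bromide
Product: 3 (3S)-1-bromo-3,7-dimethyloctane
Conditions: H2 (1 atm), PtO2 (cat.), EtOAc, rt
Reagents that add atoms: none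
Why: Heterogeneous catalytic hydrogenation in neutral EtOAc saturates the trisubstituted alkene while a primary alkyl bromide is not hydrogenolysed; the new C7 is an isopropyl carbon and no stereocentre, and C3 is untouched.

Step 3
Reactants: 4 (2E,6E)-farnesol
Product: 5 tert-butyl(diphenyl){[(2E,6E)-3,7,11-trimethyldodeca-2,6,10-trien-1-yl]oxy}silane
Conditions: TBDPSCl, imidazole, DMF, rt
Reagents that add atoms: tert-butyl(chloro)diphenylsilane, CC(C)(C)[Si](Cl)(c1ccccc1)c1ccccc1
Why: Silylation of the primary allylic alcohol gives an achiral ether that is stable to SeO2, Appel conditions and Grignard reagents.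

Step 4
Reactants: 5 farnesyl silyl ether
Product: 6 (2E,6E,10E)-12-[(tert-butyldiphenylsilyl)oxy]-2,6,10-trimethyldodeca-2,6,10-trien-1-ol
Conditions: SeO2 (cat.), tBuOOH, salicylic acid (cat.), CH2Cl2, 0 °C to rt, stopped at partial conversion
Reagents that add atoms: tert-butyl hydroperoxide, CC(C)(C)OO, whose oxygen is handed on by the catalyst selenium dioxide, O=[Se]=O
Why: SeO2 allylic oxidation (ene reaction, then [2,3]-sigmatropic shift) should attack the E-methyl group of the terminal isopropylidene, the most electron-rich alkene, while the 2,3-alkene is deactivated by the allylic silyloxy group, so the (E)-allylic alcohol is expected.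

Step 5
Reactants: 6 ω-hydroxy farnesyl silyl ether
Product: 7 {[(2E,6E,10E)-12-bromo-3,7,11-trimethyldodeca-2,6,10-trien-1-yl]oxy}(tert-butyl)diphenylsilane
Conditions: CBr4, PPh3, CH2Cl2, −20 to 0 °C
Reagents that add atoms: carbon tetrabromide, BrC(Br)(Br)Br
Why: Appel bromination of a primary allylic alcohol at low temperature runs by direct SN2 without allylic transposition and keeps the E geometry.

Step 6
Reactants: 3 (3S)-1-bromo-3,7-dimethyloctane; 7 ω-bromo farnesyl silyl ether
Product: 9 tert-butyl{[(2E,6E,10E,15S)-3,7,11,15,19-pentamethylicosa-2,6,10-trien-1-yl]oxy}diphenylsilane, via Grignard reagent 8 (not isolated)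
Conditions: 3, Mg, THF, 40 °C; then 7, Li2CuCl4 (cat.), THF, −78 to 0 °C
Reagents that add atoms: none
Why: Copper-catalysed Grignard cross-coupling with Li2CuCl4 substitutes the primary allylic bromide in the SN2 sense with retention of the E alkene; the silyl ether is no leaving group, and the stereocentre (C27') comes unchanged from 3.

Step 7
Reactants: 9 C25 silyl ether
Product: 10 (2E,6E,10E,15S)-3,7,11,15,19-pentamethylicosa-2,6,10-trien-1-ol
Conditions: Bu4NF, THF, 0 °C to rt
Reagents that add atoms: none
Why: Fluoride-driven desilylation frees the allylic alcohol without affecting the alkenes.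

Step 8
Reactants: 10 C25 allylic alcohol
Product: 11 (2E,6E,10E,15S)-1-bromo-3,7,11,15,19-pentamethylicosa-2,6,10-triene
Conditions: CBr4, PPh3, CH2Cl2, −20 to 0 °C; used without storage
Reagents that add atoms: carbon tetrabromide, BrC(Br)(Br)Br
Why: Appel bromination converts the primary allylic alcohol into the bromide with the 2E geometry kept, as is usual for prenyl-type alcohols.

Step 9
Reactants: 12 prenol (3-methylbut-2-en-1-ol)
Product: 13 tert-butyl[(3-methylbut-2-en-1-yl)oxy]diphenylsilane
Conditions: TBDPSCl, imidazole, DMF, rt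
Reagents that add atoms: tert-butyl(chloro)diphenylsilane, CC(C)(C)[Si](Cl)(c1ccccc1)c1ccccc1
Why: Silylation of a primary alcohol, chosen for the same stability reasons as in step 3.

Step 10
Reactants: 13 prenyl silyl ether
Product: 14 (E)-4-[(tert-butyldiphenylsilyl)oxy]-2-methylbut-2-en-1-ol
Conditions: SeO2 (cat.), tBuOOH, salicylic acid (cat.), CH2Cl2, 0 °C to rt
Reagents that add atoms: tert-butyl hydroperoxide, CC(C)(C)OO, whose oxygen is handed on by the catalyst selenium dioxide, O=[Se]=O
Why: SeO2 allylic oxidation of the only alkene takes the methyl group trans to the CH2O substituent, which gives the (E)-allylic alcohol.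

Step 11
Reactants: 14 (E)-hydroxy prenyl silyl ether
Product: 15 {[(E)-4-bromo-3-methylbut-2-en-1-yl]oxy}(tert-butyl)diphenylsilane
Conditions: CBr4, PPh3, CH2Cl2, −20 to 0 °C
Reagents that add atoms: carbon tetrabromide, BrC(Br)(Br)Br
Why: Appel bromination of the primary allylic alcohol by SN2, with the E geometry kept.

Step 12
Reactants: 2 (S)-citronellyl bromide
Product: 17 (2E,6S)-8-bromo-2,6-dimethyloct-2-enal, via allylic alcohol 16 (not isolated)
Conditions: SeO2 (cat.), tBuOOH, salicylic acid (cat.), CH2Cl2, rt; then MnO2, CH2Cl2, rt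
Reagents that add atoms: tert-butyl hydroperoxide, CC(C)(C)OO, whose oxygen is handed on by the catalyst selenium dioxide, O=[Se]=O
Why: SeO2 allylic oxidation of the E-methyl group of the isopropylidene followed by MnO2 oxidation of the allylic alcohol should give the (E)-enal, with the alkyl bromide and the stereocentre as spectators.

Step 13
Reactants: 17 bromo enal
Product: 18 (2E,6S)-8-bromo-2,6-dimethyloct-2-enoic acid
Conditions: NaClO2, NaH2PO4, 2-methylbut-2-ene, tBuOH/H2O, rt
Reagents that add atoms: sodium chlorite, [Na+].[O-]Cl=O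
Why: Pinnick oxidation converts the enal into the acid without touching the conjugated alkene, the scavenger alkene removing the hypochlorous acid.

Step 14
Reactants: 18 (E)-2-methylalk-2-enoic acid
Product: 19 (2R,6S)-8-bromo-2,6-dimethyloctanoic acid
Conditions: H2 (1.5–4 atm), Ru(OAc)2[(R)-H8-BINAP] (cat.), MeOH, rt
Reagents that add atoms: none
Why: Carboxylate-directed asymmetric hydrogenation of a tiglic-acid-type substrate with Ru(OAc)2[(R)-H8-BINAP] should set C2 (later C11') as R under catalyst control, the (R)-ligand being the one that gives (R)-2-methylalkanoic acids; the remote C6 centre has no influence.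

Step 15
Reactants: 19 saturated bromo acid
Product: 20 (2R,6S)-8-bromo-2,6-dimethyloctan-1-ol
Conditions: BH3·SMe2, THF, 0 °C to rt; aqueous work-up
Reagents that add atoms: none
Why: Borane reduces the carboxylic acid chemoselectively to the primary alcohol without touching the alkyl bromide or epimerising C2.

Step 16
Reactants: 20 bromo alcohol
Product: 21 (2R,6S)-8-bromo-1-chloro-2,6-dimethyloctane
Conditions: PPh3, N-chlorosuccinimide, CH2Cl2, 0 °C to rt
Reagents that add atoms: N-chlorosuccinimide, O=C1CCC(=O)N1Cl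
Why: Appel-type chlorination by SN2 at the primary carbinol gives two different halides, the bromide for the first Grignard reagent and the chloride as a latent second one.

Step 17
Reactants: 21 bromo chloride; 15 (E)-bromo prenyl silyl ether
Product: 23 tert-butyl{[(2E,7S,11R)-12-chloro-3,7,11-trimethyldodec-2-en-1-yl]oxy}diphenylsilane, via Grignard reagent 22 (not isolated)
Conditions: 21, Mg, THF, 25 °C; then 15, Li2CuCl4 (cat.), THF, −78 to 0 °C
Reagents that add atoms: none
Why: Magnesium inserts into the C–Br bond far faster than into the C–Cl bond, and the Li2CuCl4-catalysed Grignard cross-coupling substitutes the primary allylic bromide by SN2 (C4'–C5' bond) while the alkyl chloride and both stereocentres stay as they are.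

Step 18
Reactants: 23 C15 chloride; 11 C25 allylic bromide
Product: 25 tert-butyl{[(2E,7S,11R,14E,18E,22E,27S)-3,7,11,15,19,23,27,31-octamethyldotriaconta-2,14,18,22-tetraen-1-yl]oxy}diphenylsilane, via Grignard reagent 24 (not isolated)
Conditions: 23, activated Mg, THF, reflux; then 11, Li2CuCl4 (cat.), THF, −78 to 0 °C
Reagents that add atoms: none
Why: The primary chloride forms its Grignard reagent in refluxing THF, and copper-catalysed Grignard cross-coupling at the primary carbon of the allylic bromide (the γ carbon is fully substituted, which disfavours the SN2' course) should form C12'–C13' with the E alkene kept.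

Step 19
Reactants: 25 C40 silyl ether
Product: 26 (2E,7S,11R,14E,18E,22E,27S)-3,7,11,15,19,23,27,31-octamethyldotriaconta-2,14,18,22-tetraen-1-ol
Conditions: Bu4NF, THF, 0 °C to rt
Reagents that add atoms: none
Why: Fluoride-driven desilylation frees the C1' allylic alcohol and leaves the four alkenes and three stereocentres alone.

Step 20
Reactants: 26 C40 allylic alcohol
Product: 27 (2E,7S,11R,14E,18E,22E,27S)-1-bromo-3,7,11,15,19,23,27,31-octamethyldotriaconta-2,14,18,22-tetraene
Conditions: CBr4, PPh3, CH2Cl2, −20 to 0 °C; used without storage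
Reagents that add atoms: carbon tetrabromide, BrC(Br)(Br)Br
Why: Appel bromination of the primary allylic alcohol by SN2 with the 2E geometry kept.

Step 21
Reactants: 27 C40 allylic bromide; 28 prop-1-ynylmagnesium bromide
Product: 29 (5E,10S,14R,17E,21E,25E,30S)-6,10,14,18,22,26,30,34-octamethylpentatriaconta-5,17,21,25-tetraen-2-yne
Conditions: 28 (THF solution), CuCl (cat.), THF, 0 to 40 °C
Reagents that add atoms: none
Why: Copper-catalysed coupling of an alkynyl Grignard reagent with a primary allylic bromide attacks C1' (SN2 course) to give the 1,4-enyne, and the weakly basic alkynyl nucleophile should not isomerise the doubly activated CH2 group.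

Step 22
Reactants: 30 hexacarbonylchromium; 31 phenyllithium
Product: 33 pentacarbonyl[methoxy(phenyl)methylene]chromium, via lithium acylchromate 32 (not isolated)
Conditions: Et2O, 0 °C to rt; then Me3OBF4, CH2Cl2/H2O, rt
Reagents that add atoms: trimethyloxonium tetrafluoroborate, C[O+](C)C.F[B-](F)(F)F
Why: Fischer carbene synthesis: phenyllithium adds to a carbonyl ligand and the acylchromate oxygen is methylated by the oxonium salt.

Step 23
Reactants: 33 pentacarbonyl[methoxy(phenyl)methylene]chromium; 29 skipped enyne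
Product: 35 4-methoxy-3-methyl-2-[(2E,7S,11R,14E,18E,22E,27S)-3,7,11,15,19,23,27,31-octamethyldotriaconta-2,14,18,22-tetraen-1-yl]naphthalen-1-ol, via tricarbonylchromium naphthol complex 34 (not isolated)
Conditions: tBuOMe, 55 °C, argon; then CO (50 bar), 70 °C; product kept under argon
Reagents that add atoms: none
Why: Heating dissociates a cis carbonyl ligand from 33, the alkyne of 29 takes the free site and couples with the carbene carbon through its methyl-bearing carbon (the larger CH2 substituent is placed next to the incoming carbonyl), and migration of a carbonyl ligand onto the chain-bearing alkyne carbon gives a chromium-bound vinylketene. The oxygenated ring closes by 6π-electrocyclisation of this dienylketene onto an ortho carbon of the phenyl group, and tautomerisation gives the chromium-bound naphthol 34, from which CO pressure displaces the metal as Cr(CO)6. The closest known reaction type is the Dötz benzannulation of aryl(alkoxy)carbene chromium complexes with internal alkynes, which is established for 2-alkynes that carry isoprenoid chains. No stereocentre is formed, and in this neutral medium the 1,4-relationship between the alkyne-derived ring carbon and the C2'–C3' alkene, the E geometries and the three chain stereocentres should stay in place. The step needs chemoselectivity for the alkyne over the four trisubstituted alkenes and for benzannulation over indene, furan or cyclobutenone formation, which a phenyl(methoxy)carbene in an ethereal solvent at moderate temperature favours. Regioselectivity is not required, since insertion of the alkyne in the reverse orientation would only interchange the positions of OH and OMe relative to the methyl group and the chain, and the oxidation of step 24 erases that difference.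

Step 24
Reactants: 35 methoxynaphthol
Product: 36 2-methyl-3-[(2E,7S,11R,14E,18E,22E,27S)-3,7,11,15,19,23,27,31-octamethyldotriaconta-2,14,18,22-tetraen-1-yl]naphthalene-1,4-dione (target)
Conditions: (NH4)2Ce(NO3)6, MeCN/H2O, 0 °C
Reagents that add atoms: water, O
Why: Oxidative demethylation by tetravalent cerium takes two electrons from the electron-rich 4-methoxy-1-naphthol, water adds at the methoxy-bearing carbon and methanol leaves, which gives the quinone while the isolated trisubstituted alkenes should not be oxidised at 0 °C; both oxygenated ring carbons end as carbonyl groups, so the orientation of alkyne insertion in step 23 has no bearing on the product.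

**Compound list**

1 | (S)-citronellol [(3S)-3,7-dimethyloct-6-en-1-ol] | OCC[C@@H](C)CCC=C(C)C | starting material
2 | (S)-citronellyl bromide [(6S)-8-bromo-2,6-dimethyloct-2-ene] | BrCC[C@@H](C)CCC=C(C)C | intermediate
3 | (3S)-1-bromo-3,7-dimethyloctane | BrCC[C@@H](C)CCCC(C)C | intermediate
4 | (2E,6E)-farnesol | CC(C)=CCC/C(C)=C/CC/C(C)=C/CO | starting material
5 | tert-butyl(diphenyl){[(2E,6E)-3,7,11-trimethyldodeca-2,6,10-trien-1-yl]oxy}silane | CC(C)=CCC/C(C)=C/CC/C(C)=C/CO[Si](c1ccccc1)(c1ccccc1)C(C)(C)C | intermediate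
6 | (2E,6E,10E)-12-[(tert-butyldiphenylsilyl)oxy]-2,6,10-trimethyldodeca-2,6,10-trien-1-ol | OC/C(C)=C/CC/C(C)=C/CC/C(C)=C/CO[Si](c1ccccc1)(c1ccccc1)C(C)(C)C | intermediate
7 | {[(2E,6E,10E)-12-bromo-3,7,11-trimethyldodeca-2,6,10-trien-1-yl]oxy}(tert-butyl)diphenylsilane | BrC/C(C)=C/CC/C(C)=C/CC/C(C)=C/CO[Si](c1ccccc1)(c1ccccc1)C(C)(C)C | intermediate
8 | [(3S)-3,7-dimethyloctyl]magnesium bromide | Br[Mg]CC[C@@H](C)CCCC(C)C | intermediate
9 | tert-butyl{[(2E,6E,10E,15S)-3,7,11,15,19-pentamethylicosa-2,6,10-trien-1-yl]oxy}diphenylsilane | CC(C)(C)[Si](c1ccccc1)(c1ccccc1)OC/C=C(\C)CC/C=C(\C)CC/C=C(\C)CCC[C@@H](C)CCCC(C)C | intermediate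
10 | (2E,6E,10E,15S)-3,7,11,15,19-pentamethylicosa-2,6,10-trien-1-ol | OC/C=C(\C)CC/C=C(\C)CC/C=C(\C)CCC[C@@H](C)CCCC(C)C | intermediate
11 | (2E,6E,10E,15S)-1-bromo-3,7,11,15,19-pentamethylicosa-2,6,10-triene | BrC/C=C(\C)CC/C=C(\C)CC/C=C(\C)CCC[C@@H](C)CCCC(C)C | intermediate
12 | prenol (3-methylbut-2-en-1-ol) | CC(C)=CCO | starting material
13 | tert-butyl[(3-methylbut-2-en-1-yl)oxy]diphenylsilane | CC(C)=CCO[Si](c1ccccc1)(c1ccccc1)C(C)(C)C | intermediate
14 | (E)-4-[(tert-butyldiphenylsilyl)oxy]-2-methylbut-2-en-1-ol | OC/C(C)=C/CO[Si](c1ccccc1)(c1ccccc1)C(C)(C)C | intermediate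
15 | {[(E)-4-bromo-3-methylbut-2-en-1-yl]oxy}(tert-butyl)diphenylsilane | BrC/C(C)=C/CO[Si](c1ccccc1)(c1ccccc1)C(C)(C)C | intermediate
16 | (2E,6S)-8-bromo-2,6-dimethyloct-2-en-1-ol | BrCC[C@@H](C)CC/C=C(\C)CO | intermediate
17 | (2E,6S)-8-bromo-2,6-dimethyloct-2-enal | BrCC[C@@H](C)CC/C=C(\C)C=O | intermediate
18 | (2E,6S)-8-bromo-2,6-dimethyloct-2-enoic acid | BrCC[C@@H](C)CC/C=C(\C)C(=O)O | intermediate
19 | (2R,6S)-8-bromo-2,6-dimethyloctanoic acid | BrCC[C@@H](C)CCC[C@@H](C)C(=O)O | intermediate
20 | (2R,6S)-8-bromo-2,6-dimethyloctan-1-ol | BrCC[C@@H](C)CCC[C@@H](C)CO | intermediate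
21 | (2R,6S)-8-bromo-1-chloro-2,6-dimethyloctane | BrCC[C@@H](C)CCC[C@@H](C)CCl | intermediate
22 | [(3S,7R)-8-chloro-3,7-dimethyloctyl]magnesium bromide | Br[Mg]CC[C@@H](C)CCC[C@@H](C)CCl | intermediate
23 | tert-butyl{[(2E,7S,11R)-12-chloro-3,7,11-trimethyldodec-2-en-1-yl]oxy}diphenylsilane | CC(C)(C)[Si](c1ccccc1)(c1ccccc1)OC/C=C(\C)CCC[C@@H](C)CCC[C@@H](C)CCl | intermediate
24 | {(2R,6S,10E)-12-[(tert-butyldiphenylsilyl)oxy]-2,6,10-trimethyldodec-10-en-1-yl}magnesium chloride | CC(C)(C)[Si](c1ccccc1)(c1ccccc1)OC/C=C(\C)CCC[C@@H](C)CCC[C@@H](C)C[Mg]Cl | intermediate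
25 | tert-butyl{[(2E,7S,11R,14E,18E,22E,27S)-3,7,11,15,19,23,27,31-octamethyldotriaconta-2,14,18,22-tetraen-1-yl]oxy}diphenylsilane | CC(C)(C)[Si](c1ccccc1)(c1ccccc1)OC/C=C(\C)CCC[C@@H](C)CCC[C@@H](C)CC/C=C(\C)CC/C=C(\C)CC/C=C(\C)CCC[C@@H](C)CCCC(C)C | intermediate
26 | (2E,7S,11R,14E,18E,22E,27S)-3,7,11,15,19,23,27,31-octamethyldotriaconta-2,14,18,22-tetraen-1-ol | OC/C=C(\C)CCC[C@@H](C)CCC[C@@H](C)CC/C=C(\C)CC/C=C(\C)CC/C=C(\C)CCC[C@@H](C)CCCC(C)C | intermediate
27 | (2E,7S,11R,14E,18E,22E,27S)-1-bromo-3,7,11,15,19,23,27,31-octamethyldotriaconta-2,14,18,22-tetraene | BrC/C=C(\C)CCC[C@@H](C)CCC[C@@H](C)CC/C=C(\C)CC/C=C(\C)CC/C=C(\C)CCC[C@@H](C)CCCC(C)C | intermediate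
28 | prop-1-ynylmagnesium bromide | CC#C[Mg]Br | starting material
29 | (5E,10S,14R,17E,21E,25E,30S)-6,10,14,18,22,26,30,34-octamethylpentatriaconta-5,17,21,25-tetraen-2-yne | CC#CC/C=C(\C)CCC[C@@H](C)CCC[C@@H](C)CC/C=C(\C)CC/C=C(\C)CC/C=C(\C)CCC[C@@H](C)CCCC(C)C | intermediate
30 | hexacarbonylchromium | O=C=[Cr](=C=O)(=C=O)(=C=O)(=C=O)=C=O | starting material
31 | phenyllithium | [Li]c1ccccc1 | starting material
32 | lithium pentacarbonyl(benzoyl)chromate | [Li+].[O-]C(c1ccccc1)=[Cr](=C=O)(=C=O)(=C=O)(=C=O)=C=O | intermediate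
33 | pentacarbonyl[methoxy(phenyl)methylene]chromium | COC(c1ccccc1)=[Cr](=C=O)(=C=O)(=C=O)(=C=O)=C=O | intermediate
34 | tricarbonylchromium complex of 35 (metal on the newly formed oxygenated ring) | COc1c(C)c(C/C=C(\C)CCC[C@@H](C)CCC[C@@H](C)CC/C=C(\C)CC/C=C(\C)CC/C=C(\C)CCC[C@@H](C)CCCC(C)C)c(O)c2ccccc12.O=C=[Cr](=C=O)=C=O | intermediate
35 | 4-methoxy-3-methyl-2-[(2E,7S,11R,14E,18E,22E,27S)-3,7,11,15,19,23,27,31-octamethyldotriaconta-2,14,18,22-tetraen-1-yl]naphthalen-1-ol | COc1c(C)c(C/C=C(\C)CCC[C@@H](C)CCC[C@@H](C)CC/C=C(\C)CC/C=C(\C)CC/C=C(\C)CCC[C@@H](C)CCCC(C)C)c(O)c2ccccc12 | intermediate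
36 | 2-methyl-3-[(2E,7S,11R,14E,18E,22E,27S)-3,7,11,15,19,23,27,31-octamethyldotriaconta-2,14,18,22-tetraen-1-yl]naphthalene-1,4-dione | CC1=C(C/C=C(\C)CCC[C@@H](C)CCC[C@@H](C)CC/C=C(\C)CC/C=C(\C)CC/C=C(\C)CCC[C@@H](C)CCCC(C)C)C(=O)c2ccccc2C1=O | target

**Step count and risks**

Total step count: 24.
Longest linear sequence: 13 steps (steps 1, 12–21, 23 and 24, from (S)-citronellol 1 to 36).

Steps most likely to fail:

1. Step 23 (key step). The vinylcarbene and vinylketene intermediates may cyclise without, or before, carbonyl insertion to indene, furan or cyclobutenone products, or the carbene complex may decompose faster than the hindered internal alkyne inserts. The fallback buys the ring instead of building it; it sets out from bromide 27 and comes back at the target 36. Commercial 1,4-dimethoxy-2-methylnaphthalene would be brominated (Br2, CH2Cl2, 0 °C) at its only free position on the substituted ring to give 2-bromo-1,4-dimethoxy-3-methylnaphthalene F1. Magnesium in THF would convert it into (1,4-dimethoxy-3-methylnaphthalen-2-yl)magnesium bromide F2, which would be coupled with 27 under CuBr·SMe2 catalysis at the primary allylic carbon to give 1,4-dimethoxy-2-methyl-3-(C40 side chain)naphthalene F3. Oxidative demethylation of F3 with (NH4)2Ce(NO3)6 in MeCN/H2O at 0 °C would then give 36.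

2. Step 18. Magnesium insertion into the alkyl chloride may be incomplete, and the Grignard reagent may attack the γ carbon of the allylic bromide (SN2' course) or homocouple. The fallback reverses the polarity of the C12'–C13' bond; it sets out from 11 and 23 and comes back at 25. Bromide 11 with PhSO2Na in DMF would give the allylic sulfone {[(2E,6E,10E,15S)-3,7,11,15,19-pentamethylicosa-2,6,10-trien-1-yl]sulfonyl}benzene F4. Chloride 23 with NaI in refluxing butanone (Finkelstein exchange) would give tert-butyl{[(2E,7S,11R)-12-iodo-3,7,11-trimethyldodec-2-en-1-yl]oxy}diphenylsilane F5. Deprotonation of F4 with n-butyllithium in THF at −78 °C would give the lithiated sulfone F6, which would be alkylated with F5 (THF/DMPU) to the 13-(phenylsulfonyl) derivative of 25, F7, as a mixture of C13 epimers. Palladium-catalysed reductive desulfonylation (PdCl2(dppp) cat., LiBHEt3, THF, 0 °C), which delivers hydride to the less substituted allyl terminus and keeps the alkene in place, would give 25.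

3. Step 4. The SeO2 oxidation of a triene may stop at low conversion, over-oxidise to the enal or attack internal allylic positions. The fallback cleaves and rebuilds the terminal alkene; it sets out from 5 and comes back at 6. N-Bromosuccinimide in THF/H2O at 0 °C would add selectively to the terminal alkene to give the bromohydrin (6E,10E)-3-bromo-12-[(tert-butyldiphenylsilyl)oxy]-2,6,10-trimethyldodeca-6,10-dien-2-ol F8. K2CO3 in MeOH would close it to the terminal epoxide tert-butyl{[(2E,6E)-9-(3,3-dimethyloxiran-2-yl)-3,7-dimethylnona-2,6-dien-1-yl]oxy}diphenylsilane F9. H5IO6 in THF/Et2O would cleave the epoxide to (4E,8E)-10-[(tert-butyldiphenylsilyl)oxy]-4,8-dimethyldeca-4,8-dienal F10. Wittig olefination with ethyl 2-(triphenylphosphoranylidene)propanoate in CH2Cl2 would give the (E)-enoate ethyl (2E,6E,10E)-12-[(tert-butyldiphenylsilyl)oxy]-2,6,10-trimethyldodeca-2,6,10-trienoate F11, and iBu2AlH in toluene at −78 °C would reduce it to 6.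

Further compounds
F1 | step 23 | 2-bromo-1,4-dimethoxy-3-methylnaphthalene | COc1c(C)c(Br)c(OC)c2ccccc12
F2 | step 23 | (1,4-dimethoxy-3-methylnaphthalen-2-yl)magnesium bromide | COc1c(C)c([Mg]Br)c(OC)c2ccccc12
F3 | step 23 | 1,4-dimethoxy-2-methyl-3-[(2E,7S,11R,14E,18E,22E,27S)-3,7,11,15,19,23,27,31-octamethyldotriaconta-2,14,18,22-tetraen-1-yl]naphthalene | COc1c(C)c(C/C=C(\C)CCC[C@@H](C)CCC[C@@H](C)CC/C=C(\C)CC/C=C(\C)CC/C=C(\C)CCC[C@@H](C)CCCC(C)C)c(OC)c2ccccc12
F4 | step 18 | {[(2E,6E,10E,15S)-3,7,11,15,19-pentamethylicosa-2,6,10-trien-1-yl]sulfonyl}benzene | O=S(=O)(c1ccccc1)C/C=C(\C)CC/C=C(\C)CC/C=C(\C)CCC[C@@H](C)CCCC(C)C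
F5 | step 18 | tert-butyl{[(2E,7S,11R)-12-iodo-3,7,11-trimethyldodec-2-en-1-yl]oxy}diphenylsilane | CC(C)(C)[Si](c1ccccc1)(c1ccccc1)OC/C=C(\C)CCC[C@@H](C)CCC[C@@H](C)CI
F6 | step 18 | lithium salt of the α-sulfonyl carbanion of F4 | [Li+].O=S(=O)(c1ccccc1)[CH-]/C=C(\C)CC/C=C(\C)CC/C=C(\C)CCC[C@@H](C)CCCC(C)C
F7 | step 18 | tert-butyl{[(2E,7S,11R,13RS,14E,18E,22E,27S)-3,7,11,15,19,23,27,31-octamethyl-13-(phenylsulfonyl)dotriaconta-2,14,18,22-tetraen-1-yl]oxy}diphenylsilane | CC(C)(C)[Si](c1ccccc1)(c1ccccc1)OC/C=C(\C)CCC[C@@H](C)CCC[C@@H](C)CC(/C=C(\C)CC/C=C(\C)CC/C=C(\C)CCC[C@@H](C)CCCC(C)C)S(=O)(=O)c1ccccc1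
F8 | step 4 | (6E,10E)-3-bromo-12-[(tert-butyldiphenylsilyl)oxy]-2,6,10-trimethyldodeca-6,10-dien-2-ol (racemic at C3) | CC(C)(O)C(Br)CC/C(C)=C/CC/C(C)=C/CO[Si](c1ccccc1)(c1ccccc1)C(C)(C)C
F9 | step 4 | tert-butyl{[(2E,6E)-9-(3,3-dimethyloxiran-2-yl)-3,7-dimethylnona-2,6-dien-1-yl]oxy}diphenylsilane | CC1(C)OC1CC/C(C)=C/CC/C(C)=C/CO[Si](c1ccccc1)(c1ccccc1)C(C)(C)C
F10 | step 4 | (4E,8E)-10-[(tert-butyldiphenylsilyl)oxy]-4,8-dimethyldeca-4,8-dienal | O=CCC/C(C)=C/CC/C(C)=C/CO[Si](c1ccccc1)(c1ccccc1)C(C)(C)C
F11 | step 4 | ethyl (2E,6E,10E)-12-[(tert-butyldiphenylsilyl)oxy]-2,6,10-trimethyldodeca-2,6,10-trienoate | CCOC(=O)/C(C)=C/CC/C(C)=C/CC/C(C)=C/CO[Si](c1ccccc1)(c1ccccc1)C(C)(C)C
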